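## Retrosynthetic overview

- **Endgame:** the oxirane comes last, by catalyst-controlled epoxidation of a 2-substituted acrolein. That enal comes from allylic oxidation of an isopropenyl group. The C6 ester and the free C9–OH come from acylation and then desilylation.
- **Core:** the bicyclic core is built from two acyclic fragments in one flask. C7–C8 forms by 2-alkoxycarbonyl-allylboration, which closes the cis γ-lactone. C5–C6 then forms by carbonyl-ene closure, which gives the cyclohexane, the C6–OH and the isopropenyl group.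
- **Aldehyde fragment:** iridium-catalysed tert-(hydroxy)prenylation of dimethoxyacetaldehyde with isoprene monoxide sets C9 and C10. Oxidation, silylation, Wittig olefination and acetal hydrolysis follow.
- **Boronate fragment:** the Baylis–Hillman adduct of the same dimethoxyacetaldehyde with methyl acrylate is acetylated and then borylated at the allylic position.
- **Ring order:** γ-lactone, then cyclohexane (same operation), then oxirane.

Locants (elemane numbering): C10 is the quaternary carbon (CH3 = C14, vinyl = C1/C2). C5 bears the C4/C3/C15 side chain. C6 is the ester carbinol. C7 and C8 are the lactone fusion carbons, with O on C8. C9 is the free carbinol. C11–C13 are the acrylate carbons.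

Assumption: the facial sense of the (R)-Tol-BINAP iridium catalyst (step 1) is as stated; both antipodes are commercial and the other one is used if the sense proves opposite. The facial sense of the prolinol catalyst (step 13), also commercial as both antipodes, is not assigned in advance.

## Route

**Step 1**
Reactants: 1 2,2-dimethoxyacetaldehyde (commercial aqueous solution, dried); 2 2-methyl-2-vinyloxirane (isoprene monoxide, racemic)
Product: 3 (2S,3R)-2-ethenyl-4,4-dimethoxy-2-methylbutane-1,3-diol
Conditions: [Ir(cod)Cl]2 (2.5 mol %), (R)-Tol-BINAP, 4-cyano-3-nitrobenzoic acid, allyl acetate (precatalyst), K3PO4 (5 mol %), i-PrOH (2 equiv), THF, 60 °C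
Reagents that add atoms: none
Why: Iridium-catalysed transfer-hydrogenative carbonyl tert-(hydroxy)prenylation, in which 2 opens to an (E)-σ-allyliridium that adds through its tertiary carbon via a closed chair (CH2O equatorial, CH3 axial, hence the anti C9/C10 relationship) while the ligand selects the aldehyde face, so C9 (R) and C10 (S) are both set here.

**Step 2**
Reactants: 3 (2S,3R)-2-ethenyl-4,4-dimethoxy-2-methylbutane-1,3-diol
Product: 4 (2R,3R)-2-ethenyl-3-hydroxy-4,4-dimethoxy-2-methylbutanal
Conditions: TEMPO (10 mol %), PhI(OAc)2 (1.1 equiv), CH2Cl2, 23 °C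
Reagents that add atoms: none
Why: Oxoammonium (TEMPO/PhI(OAc)2) oxidation takes the primary carbinol in preference to the hindered secondary one, and the α-carbon is quaternary so nothing can epimerise.

**Step 3**
Reactants: 4 (2R,3R)-2-ethenyl-3-hydroxy-4,4-dimethoxy-2-methylbutanal
Product: 5 (2R,3R)-3-[(tert-butyldimethylsilyl)oxy]-2-ethenyl-4,4-dimethoxy-2-methylbutanal
Conditions: TBSOTf (1.2 equiv), 2,6-lutidine, CH2Cl2, −78 to −20 °C
Reagents that add atoms: tert-butyldimethylsilyl triflate, CC(C)(C)[Si](C)(C)OS(=O)(=O)C(F)(F)F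
Why: Silyl triflate etherification of the hindered C9–OH blocks retro-aldol cleavage in the next step, and the aldehyde cannot enolise, so no stereocentre is touched.

**Step 4**
Reactants: 5 (2R,3R)-3-[(tert-butyldimethylsilyl)oxy]-2-ethenyl-4,4-dimethoxy-2-methylbutanal
Product: 6 tert-butyl{[(2R,3S)-3-ethenyl-1,1-dimethoxy-3,5-dimethylhex-4-en-2-yl]oxy}dimethylsilane
Conditions: i-PrPPh3I, n-BuLi, THF, 0 °C; then 5, −78 to 23 °C
Reagents that add atoms: isopropyltriphenylphosphonium iodide, CC(C)[P+](c1ccccc1)(c1ccccc1)c1ccccc1.[I-]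
Why: Wittig olefination with the non-stabilised isopropylidene ylide installs the C5=C4(CH3)2 ene donor, and two identical methyl groups mean there is no alkene geometry to control.

**Step 5**
Reactants: 6 tert-butyl{[(2R,3S)-3-ethenyl-1,1-dimethoxy-3,5-dimethylhex-4-en-2-yl]oxy}dimethylsilane
Product: 7 (2R,3S)-2-[(tert-butyldimethylsilyl)oxy]-3-ethenyl-3,5-dimethylhex-4-enal
Conditions: TFA–H2O (9:1), CH2Cl2, 0 °C
Reagents that add atoms: water, O
Why: Acid-catalysed acetal hydrolysis frees the C8 aldehyde, the hindered secondary TBS ether survives, and neither alkene can reach the oxocarbenium carbon through a ring larger than four atoms with a stabilised cation.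

**Step 6**
Reactants: 1 2,2-dimethoxyacetaldehyde; 8 methyl acrylate
Product: 9 methyl 3-hydroxy-4,4-dimethoxy-2-methylidenebutanoate (racemic)
Conditions: DABCO (1 equiv), 1,4-dioxane–H2O (1:1), 23 °C
Reagents that add atoms: none
Why: Morita–Baylis–Hillman reaction of an activated α,α-dialkoxy aldehyde, whose racemic carbinol centre is erased in step 8.

**Step 7**
Reactants: 9 methyl 3-hydroxy-4,4-dimethoxy-2-methylidenebutanoate
Product: 10 methyl 3-acetoxy-4,4-dimethoxy-2-methylidenebutanoate (racemic)
Conditions: Ac2O, pyridine, DMAP (cat.), CH2Cl2, 0 to 23 °C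
Reagents that add atoms: acetic anhydride, CC(=O)OC(C)=O
Why: DMAP-catalysed acetylation turns the allylic hydroxyl into a leaving group for π-allyl formation.

**Step 8**
Reactants: 10 methyl 3-acetoxy-4,4-dimethoxy-2-methylidenebutanoate
Product: 11 methyl (2E)-4,4-dimethoxy-2-[(4,4,5,5-tetramethyl-1,3,2-dioxaborolan-2-yl)methyl]but-2-enoate
Conditions: B2pin2 (1.1 equiv), Pd2(dba)3 (2.5 mol %), PhMe, 50 °C
Reagents that add atoms: bis(pinacolato)diboron, CC1(C)OB(OC1(C)C)B1OC(C)(C)C(C)(C)O1
Why: Allylic Miyaura-type borylation by zerovalent palladium places boron on the free CH2 terminus of the π-allyl and gives the usual Baylis–Hillman-derived geometry, with the acetal carbon cis to CH2B and trans to the ester.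

**Step 9 (key step)**
Reactants: 7 (2R,3S)-2-[(tert-butyldimethylsilyl)oxy]-3-ethenyl-3,5-dimethylhex-4-enal; 11 methyl (2E)-4,4-dimethoxy-2-[(pinacolboryl)methyl]but-2-enoate
Product: 15 (3aS,4R,5S,6S,7R,7aS)-7-[(tert-butyldimethylsilyl)oxy]-6-ethenyl-4-hydroxy-6-methyl-3-methylidene-5-(prop-1-en-2-yl)hexahydro-1-benzofuran-2(3H)-one, via open-chain pinacol borate 12 (not isolated), via lactone acetal 13 (not isolated), via lactone aldehyde 14 (not isolated)
Conditions: PhMe, 90 °C, 36 h; then MeCN–H2O (4:1), Sc(OTf)3 (5 mol %), 0 to 23 °C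
Reagents that add atoms: water, O
Why: Proposed new method: thermal 2-alkoxycarbonyl-allylboration through a closed chair (aldehyde chain equatorial, acetal carbon of 11 axial) joins C7–C8 syn, with the aldehyde face fixed by a Cornforth arrangement (C9–O anti to C=O, quaternary C10 anti to the incoming carbon, H9 facing the axial acetal carbon); the boron alkoxide then closes the cis lactone, the water-rich Lewis acid medium hydrolyses the acetal (water outruns the alkene for the oxocarbenium ion), and the freed C6 aldehyde, held cis to the side chain on the lactone, closes C5–C6 by a concerted carbonyl-ene reaction through a chair with C11, C9–OTBS, vinyl, the new OH and the new isopropenyl all equatorial; the closest known types are allylboration/lactonisation to α-methylene-γ-butyrolactones and the citronellal-to-isopulegol cyclisation.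

**Step 10**
Reactants: 15 bicyclic C6 alcohol
Product: 16 (3aS,4R,5S,6S,7R,7aS)-7-[(tert-butyldimethylsilyl)oxy]-6-ethenyl-6-methyl-3-methylidene-2-oxo-5-(prop-1-en-2-yl)octahydro-1-benzofuran-4-yl 2-methylpropanoate
Conditions: (i-PrCO)2O, Et3N, DMAP, CH2Cl2, 23 °C
Reagents that add atoms: isobutyric anhydride, CC(C)C(=O)OC(=O)C(C)C
Why: DMAP-catalysed acylation of the only free hydroxyl proceeds with retention at C6.

**Step 11**
Reactants: 16 silylated isobutyrate
Product: 17 (3aS,4R,5S,6S,7R,7aS)-6-ethenyl-7-hydroxy-6-methyl-3-methylidene-2-oxo-5-(prop-1-en-2-yl)octahydro-1-benzofuran-4-yl 2-methylpropanoate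
Conditions: HF·pyridine, THF, 0 to 23 °C
Reagents that add atoms: none
Why: Acidic fluoride desilylation frees C9–OH without base, so there is no acyl migration and no Michael addition to the methylene lactone.

**Step 12**
Reactants: 17 C9 alcohol with isopropenyl group
Product: 18 (3aS,4R,5R,6S,7R,7aS)-6-ethenyl-7-hydroxy-6-methyl-3-methylidene-2-oxo-5-(3-oxoprop-1-en-2-yl)octahydro-1-benzofuran-4-yl 2-methylpropanoate
Conditions: SeO2 (1.2 equiv), 1,4-dioxane, 70 °C
Reagents that add atoms: selenium dioxide, O=[Se]=O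
Why: Riley allylic oxidation (ene reaction, then [2,3]-shift) attacks the only electron-rich alkene that has an allylic CH3, because the vinyl group has no allylic hydrogen and the methylene lactone is electron-poor.

**Step 13**
Reactants: 18 2-substituted acrolein
Product: 19 (3aS,4S,5S,6S,7R,7aS)-6-ethenyl-5-[(2R)-2-formyloxiran-2-yl]-7-hydroxy-6-methyl-3-methylidene-2-oxooctahydro-1-benzofuran-4-yl 2-methylpropanoate (target)
Conditions: 2-{diphenyl[(methyldiphenylsilyl)oxy]methyl}pyrrolidine (20 mol %, enantiomer chosen for the (R)-oxirane), 30 % aq. H2O2, CH2Cl2, 23 °C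
Reagents that add atoms: hydrogen peroxide, OO
Why: Iminium/enamine organocatalytic Weitz–Scheffer-type epoxidation of an α-substituted acrolein activates only the enal and not the lactone, and ring closure of the enamine on the face left open by the bulky silyloxy-diphenylmethyl group sets the quaternary oxirane carbon as R.

## Compound list

| No. | Name | SMILES | Role |
|---|---|---|---|
| 1 | 2,2-dimethoxyacetaldehyde | COC(OC)C=O | starting material |
| 2 | 2-methyl-2-vinyloxirane | C=CC1(C)CO1 | starting material |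
| 3 | (2S,3R)-2-ethenyl-4,4-dimethoxy-2-methylbutane-1,3-diol | COC(OC)[C@H](O)[C@@](C)(C=C)CO | intermediate |
| 4 | (2R,3R)-2-ethenyl-3-hydroxy-4,4-dimethoxy-2-methylbutanal | COC(OC)[C@H](O)[C@@](C)(C=C)C=O | intermediate |
| 5 | (2R,3R)-3-(TBS-oxy)-2-ethenyl-4,4-dimethoxy-2-methylbutanal | COC(OC)[C@H](O[Si](C)(C)C(C)(C)C)[C@@](C)(C=C)C=O | intermediate |
| 6 | TBS ether of (2R,3S)-3-ethenyl-1,1-dimethoxy-3,5-dimethylhex-4-en-2-ol | COC(OC)[C@H](O[Si](C)(C)C(C)(C)C)[C@@](C)(C=C)C=C(C)C | intermediate |
| 7 | (2R,3S)-2-(TBS-oxy)-3-ethenyl-3,5-dimethylhex-4-enal | O=C[C@H](O[Si](C)(C)C(C)(C)C)[C@@](C)(C=C)C=C(C)C | intermediate |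
| 8 | methyl acrylate | C=CC(=O)OC | starting material |
| 9 | methyl 3-hydroxy-4,4-dimethoxy-2-methylidenebutanoate (racemic) | COC(OC)C(O)C(=C)C(=O)OC | intermediate |
| 10 | methyl 3-acetoxy-4,4-dimethoxy-2-methylidenebutanoate (racemic) | COC(OC)C(OC(C)=O)C(=C)C(=O)OC | intermediate |
| 11 | methyl (2E)-4,4-dimethoxy-2-[(pinacolboryl)methyl]but-2-enoate | COC(OC)/C=C(\CB1OC(C)(C)C(C)(C)O1)C(=O)OC | intermediate |
| 12 | methyl (3R,4S,5R,6S)-5-(TBS-oxy)-3-(dimethoxymethyl)-6-ethenyl-6,8-dimethyl-2-methylidene-4-[(pinacolboryl)oxy]non-7-enoate | COC(OC)[C@H](C(=C)C(=O)OC)[C@H](OB1OC(C)(C)C(C)(C)O1)[C@H](O[Si](C)(C)C(C)(C)C)[C@@](C)(C=C)C=C(C)C | intermediate (not isolated) |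
| 13 | (4R,5S)-5-[(1R,2S)-1-(TBS-oxy)-2-ethenyl-2,4-dimethylpent-3-en-1-yl]-4-(dimethoxymethyl)-3-methylideneoxolan-2-one | COC(OC)[C@@H]1C(=C)C(=O)O[C@@H]1[C@H](O[Si](C)(C)C(C)(C)C)[C@@](C)(C=C)C=C(C)C | intermediate (not isolated) |
| 14 | (2S,3R)-2-[(1R,2S)-1-(TBS-oxy)-2-ethenyl-2,4-dimethylpent-3-en-1-yl]-4-methylidene-5-oxooxolane-3-carbaldehyde | O=C[C@@H]1C(=C)C(=O)O[C@@H]1[C@H](O[Si](C)(C)C(C)(C)C)[C@@](C)(C=C)C=C(C)C | intermediate (not isolated) |
| 15 | bicyclic C6 alcohol (3aS,4R,5S,6S,7R,7aS), C9–OTBS | C=C[C@@]1(C)[C@H](C(C)=C)[C@@H](O)[C@@H]2C(=C)C(=O)O[C@@H]2[C@@H]1O[Si](C)(C)C(C)(C)C | intermediate |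
| 16 | C6 isobutyrate, C9–OTBS | C=C[C@@]1(C)[C@H](C(C)=C)[C@@H](OC(=O)C(C)C)[C@@H]2C(=C)C(=O)O[C@@H]2[C@@H]1O[Si](C)(C)C(C)(C)C | intermediate |
| 17 | C6 isobutyrate, C9–OH, isopropenyl at C5 | C=C[C@@]1(C)[C@H](C(C)=C)[C@@H](OC(=O)C(C)C)[C@@H]2C(=C)C(=O)O[C@@H]2[C@@H]1O | intermediate |
| 18 | C15 enal | C=C[C@@]1(C)[C@H](C(=C)C=O)[C@@H](OC(=O)C(C)C)[C@@H]2C(=C)C(=O)O[C@@H]2[C@@H]1O | intermediate |
| 19 | CNP0127398.1 | C=C[C@@]1(C)[C@H]([C@]2(C=O)CO2)[C@@H](OC(=O)C(C)C)[C@@H]2C(=C)C(=O)O[C@@H]2[C@@H]1O | target |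

## Step count and risks

Total step count: 13. Longest linear sequence: 10 (steps 1–5 and 9–13).

The three steps most likely to fail are 9, 12 and 13.

**Step 9.**
- Risks: the acetal may be trapped by the alkene as a methyl ether, the ene closure may stall, or the C9 silyl ether may be lost in the wet Lewis acid.
- Start and first move: the fallback sets out from 13, isolated by stopping after the thermal stage. Hydrolysis in AcOH–H2O–THF gives lactone aldehyde 14.
- Ring closure: isobutyric anhydride with anhydrous Sc(OTf)3 (2 mol %) in CH2Cl2 converts 14 into the geminal diisobutyrate (acylal) F1. The same Lewis acid ionises F1 to an acyloxycarbenium ion. That ion is captured by the trisubstituted alkene in a cationic Prins-type ene closure.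
- Return: the six-membered ring and the C6 isobutyrate are made together, without water or methanol present, and the sequence rejoins the route at 16.

**Step 12.**
- Risks: over-oxidation, attack at the tertiary C5–H, or a stop at the alcohol.
- Fallback: it sets out from 17. Ene-type allylic chlorination of the isopropenyl group with Ca(OCl)2 and solid CO2 in CH2Cl2–H2O gives the allylic chloride F2. N-Methylmorpholine N-oxide in MeCN then displaces chloride and collapses to the aldehyde, and the sequence rejoins the route at 18.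

**Step 13.**
- Risks: a mismatched catalyst/substrate pairing, or amine addition to the lactone.
- Reduction: the fallback sets out from 18. 1,2-Reduction with NaBH4/CeCl3·7H2O in MeOH at −78 °C gives the allylic alcohol F3.
- Epoxidation: Sharpless asymmetric epoxidation (Ti(OiPr)4, L-(+)-diethyl tartrate, t-BuOOH, 4 Å sieves, CH2Cl2, −20 °C) gives the epoxy alcohol F4. Its facial sense matches that for (S)-2-substituted glycidols.
- Return: TEMPO/PhI(OAc)2 oxidises only the primary alcohol, and the sequence rejoins the route at 19.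

## Further compounds

F1 | step 9 | geminal diisobutyrate (acylal) of lactone aldehyde 14 | CC(C)C(=O)OC(OC(=O)C(C)C)[C@@H]1C(=C)C(=O)O[C@@H]1[C@H](O[Si](C)(C)C(C)(C)C)[C@@](C)(C=C)C=C(C)C
F2 | step 12 | C15 allylic chloride of 17 | C=C[C@@]1(C)[C@H](C(=C)CCl)[C@@H](OC(=O)C(C)C)[C@@H]2C(=C)C(=O)O[C@@H]2[C@@H]1O
F3 | step 13 | C15 allylic alcohol (18 with CH2OH in place of CHO) | C=C[C@@]1(C)[C@H](C(=C)CO)[C@@H](OC(=O)C(C)C)[C@@H]2C(=C)C(=O)O[C@@H]2[C@@H]1O
F4 | step 13 | epoxy alcohol (19 with CH2OH in place of CHO) | C=C[C@@]1(C)[C@H]([C@]2(CO)CO2)[C@@H](OC(=O)C(C)C)[C@@H]2C(=C)C(=O)O[C@@H]2[C@@H]1O
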